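The rate constants come from no measurement, and the outcome is calculated.

The constants first, as they stand for both flasks:

- oak: substrate 0.50 M; first nucleophile 1.00 equiv; second nucleophile 3.00 equiv; time 6.0 h
- cedar: substrate 0.50 M; first nucleophile 2.00 equiv; second nucleophile 3.00 equiv; time 6.0 h

    target ⇌ isomer of the product (K1 = 0.37, k1 = 1.7 × 10⁻⁴ min⁻¹)
    substrate → intermediate (k2 = 0.032 min⁻¹)
    first nucleophile + intermediate → target (k3 = 0.14 M⁻¹ min⁻¹)
    intermediate → solvolysis product (k4 = 0.0036 min⁻¹)
    substrate ⇌ dormant form (K5 = 0.87, k5 = 0.010 min⁻¹)
    second nucleophile + intermediate → other capture product (k6 = 0.025 M⁻¹ min⁻¹)

- which of these there is most of at the end, counted by the substrate in it, oak (isomer of the product / target / other capture product / solvolysis product)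
- which of these there is most of at the end, counted by the substrate in it, cedar (isomer of the product / target / other capture product / solvolysis product)
- amount of the one of these that there is most of at the end, in percent of the substrate charged, oak
- amount of the one of these that there is most of at the end, in percent of the substrate charged, cedar

*What happens to substrate once it is intermediate?* Each way out is first order in intermediate, so c(intermediate) cancels from any ratio of them. In oak as charged, the rates per unit of intermediate are 0.0700 min⁻¹ to target, 0.0375 min⁻¹ to other capture product and 0.0036 min⁻¹ to solvolysis product. The starting share to target in oak is therefore 63.0%.

*Why not stop there?* Each portion of target takes one first nucleophile, and oak charges 1.00 equiv, so c(first nucleophile) falls as material passes. Every portion of substrate meets that concentration at its own passing, so the mean belongs over the substrate passed through, not over the clock. With a steady share the fall is a straight line in material passed, and the mean is its midpoint, 0.342 M. That gives oak a share of 53.8%, lower than the start.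

*But that midpoint used the starting share. What error does this make?* Taking the midpoint again with the new share gives oak 0.365 M and a share of 55.4%. The step is 1.6 percentage points, against 9.2 points before, and I stop here. This is the capture share: the part of what leaves the intermediate that goes to target, with first nucleophile at its mean over the substrate passed through. Second nucleophile I hold at its charge, though in oak its midpoint lies 7.43% below it.

*And the isomer?* The forward constant of isomerisation times the time is 6.12%. I take that as the fraction of target lost, and I count substrate and dormant form as passed through. Oak then ends with most target, at 52.1%.

*Cedar?* The same turns run from 77.3% through 73.3% to 73.6%. Cedar ends with most target, at 69.1%.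

The forecast names target for oak at 52%, from 47% to 57%, and target for cedar at 69%, from 64% to 74%. Of the first nucleophile it says “its depletion matters, especially in oak”.

The simulation gives target at 51.9% in oak and target at 69.0% in cedar, inside both ranges of the forecast. In oak, target and isomer together hold 55.7% of the substrate found in target, isomer, other capture product and solvolysis product, against the capture share of 55.4%, and at 0.402 h the intermediate was going to target 1.5 times as fast as to other capture product. The neighbour of oak with 5.10 equiv of second nucleophile keeps 56% of its first nucleophile, and the capture share at the midpoint of that fall, less the same isomer loss, comes to 42.0%. That flask ends with 42.2% of target.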